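The whole route rests on deleting the chlorine-bearing carbon C10 (prostanoid numbering) from the cyclopentenone ring C8–C12. The feature exploited is the C9(=O)–C10(Cl)=C11 chloroenone: without C10, the ring C8–C9–C11–C12 is a cyclobutanone with a mirror plane through C9 and C12, so the lone stereocentre C12 reduces to a choice between enantiotopic methylenes. The key step adds dichlorocarbene to the C9=C11 bond of the precursor, a cyclobutene bearing a triethylsilyl enol ether at C9 and OTBS plus the (Z)-oct-2-enyl chain at C12. Opening of the bicyclo[2.1.0]pentane forms C9–C10 and C10–C11, enlarges the ring and installs the C10 chlorine in one operation.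

Key step: step 8

Remarks on the chemistry
- Positions are given in prostanoid numbering: C1 is the ester carbon, C8–C12 the ring, C13–C20 the octenyl chain.
- The amide of step 7 is defined as the enantiomer that removes a proton from the methylene that becomes C11, giving (S)-14. The sense of induction has to be checked on the first run; both enantiomers of the amide are equally available.
- Precursor design: the enol ether is carried as the triethylsilyl ether so that it survives removal of the chiral amine and contact with tert-butoxide. Compound 14 is kept at or below 0 °C, because 3-siloxycyclobutenes open to dienes near room temperature.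
- Side chain: C1–C6 are taken from hex-5-ynoic acid, whose dianion can be hydroxymethylated cleanly to add C7; a terminal alkyne cannot be deprotonated selectively next to a methyl ester.

Step 1
Reactants: 1 3-chloro-2-(chloromethyl)prop-1-ene
Product: 2 2,2-bis(chloromethyl)oxirane
Conditions: mCPBA, ClCH2CH2Cl, 70 °C, cat. 2,6-di-tert-butyl-4-methylphenol
Reagents that add atoms: 3-chloroperoxybenzoic acid, OOC(=O)c1cccc(Cl)c1
Why: Prilezhaev epoxidation; the alkene is deactivated by its two allylic chlorines, so hot peracid with a radical scavenger is used, and no stereocentre is formed because the product has a mirror plane.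

Step 2
Reactants: 2 2,2-bis(chloromethyl)oxirane; 3 hept-1-yne
Product: 5 1-chloro-2-(chloromethyl)dec-4-yn-2-ol, via hept-1-ynyllithium 4 (not isolated)
Conditions: 3, n-BuLi, THF, −78 °C; BF3·OEt2; then 2, −78 °C; aq. NH4Cl at −78 °C
Reagents that add atoms: none
Why: Yamaguchi–Hirao alkynylation (BF3-promoted SN2 opening of an epoxide by a lithium acetylide); attack occurs at the unsubstituted oxirane CH2 because ionisation at the other carbon is disfavoured by its two chloromethyl groups, the cold quench keeps the bis-chlorohydrin from closing to an epoxide, and the product is achiral.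

Step 3
Reactants: 5 1-chloro-2-(chloromethyl)dec-4-yn-2-ol
Product: 6 (Z)-1-chloro-2-(chloromethyl)dec-4-en-2-ol
Conditions: H2 (1 atm), Pd/CaCO3 poisoned with Pb(OAc)2 (Lindlar catalyst), quinoline, EtOAc, 20 °C
Reagents that add atoms: none
Why: Lindlar semihydrogenation; syn delivery of H2 on the poisoned catalyst sets the C14=C15 Z geometry, the primary chlorides are inert, and the step is placed before sulfur enters the molecule because sulfur would poison the catalyst.

Step 4
Reactants: 6 (Z)-1-chloro-2-(chloromethyl)dec-4-en-2-ol; 7 1,3-dithiane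
Product: 11 2-[(Z)-oct-2-en-1-yl]-5,9-dithiaspiro[3.5]nonan-2-ol, via 2-lithio-1,3-dithiane 8 (not isolated), via chloromethyl oxirane 9 (not isolated), via epoxy dithiane 10 (not isolated)
Conditions: 7, n-BuLi (1.0 equiv), THF, −30 °C; add 6 pre-treated with n-BuLi (1.0 equiv, THF, −78 °C); −30 → 20 °C; recool to −30 °C, n-BuLi (1.1 equiv), → 20 °C; aq. NH4Cl
Reagents that add atoms: none
Why: Corey–Seebach dithiane bis-alkylation in its epihalohydrin form; the lithium alkoxide of 6 closes to oxirane 9, lithiodithiane 8 opens it at CH2, the new alkoxide expels the second chloride to give 10, and the second lithiation closes the four-membered ring on the oxirane CH2 (the three-ring alternative would need SN2 at a fully substituted carbon), giving an achiral product.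

Step 5
Reactants: 11 2-[(Z)-oct-2-en-1-yl]-5,9-dithiaspiro[3.5]nonan-2-ol
Product: 12 tert-butyldimethyl({2-[(Z)-oct-2-en-1-yl]-5,9-dithiaspiro[3.5]nonan-2-yl}oxy)silane
Conditions: TBSOTf, 2,6-lutidine, CH2Cl2, 0 → 20 °C
Reagents that add atoms: tert-butyldimethylsilyl trifluoromethanesulfonate, CC(C)(C)[Si](C)(C)OS(=O)(=O)C(F)(F)F
Why: Silylation of a tertiary alcohol with a silyl triflate and a hindered pyridine base; the carbinol is capped before the ketone is unmasked so that the β-hydroxycyclobutanone cannot open by retro-aldol cleavage.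

Step 6
Reactants: 12 tert-butyldimethyl({2-[(Z)-oct-2-en-1-yl]-5,9-dithiaspiro[3.5]nonan-2-yl}oxy)silane
Product: 13 3-[(tert-butyldimethylsilyl)oxy]-3-[(Z)-oct-2-en-1-yl]cyclobutan-1-one
Conditions: PhI(OCOCF3)2, MeCN–H2O (9:1), 0 °C, 15 min
Reagents that add atoms: water, O
Why: Oxidative dethioacetalisation with a hypervalent iodine reagent; sulfur is oxidised much faster than the Z-alkene, water captures the thionium ion, and the tertiary silyl ether survives the brief exposure to trifluoroacetic acid.

Step 7
Reactants: 13 3-[(tert-butyldimethylsilyl)oxy]-3-[(Z)-oct-2-en-1-yl]cyclobutan-1-one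
Product: 14 (S)-3-[(tert-butyldimethylsilyl)oxy]-3-[(Z)-oct-2-en-1-yl]-1-[(triethylsilyl)oxy]cyclobut-1-ene
Conditions: C2-symmetric bis(1-phenylethyl)amine (whichever enantiomer gives (S)-14), n-BuLi, THF, −78 → 0 °C; Et3SiCl; then 13 added slowly at −100 °C; cold pentane/aq. NaHCO3 work-up, filtration through Et3N-deactivated SiO2 at 0 °C, used at once
Reagents that add atoms: chlorotriethylsilane, CC[Si](Cl)(CC)CC
Why: Enantiotopic-group-selective deprotonation by a C2-symmetric chiral lithium amide under internal silyl chloride quench, the reaction type established for 3-substituted cyclobutanones; C12 becomes stereogenic because the amide removes a proton from the methylene that becomes C11 and not from C8, the bulky OTBS group confining the base to the opposite ring face so that its left/right preference becomes a choice between the two methylenes.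

Step 8
Reactants: 14 (S)-3-[(tert-butyldimethylsilyl)oxy]-3-[(Z)-oct-2-en-1-yl]-1-[(triethylsilyl)oxy]cyclobut-1-ene; 15 chloroform
Product: 18 (S)-4-[(tert-butyldimethylsilyl)oxy]-2-chloro-4-[(Z)-oct-2-en-1-yl]cyclopent-2-en-1-one, via dichlorocarbene 16 (not isolated), via dichlorobicyclopentane adduct 17 (not isolated)
Conditions: CHCl3 (1.5 equiv), KOtBu (1.2 equiv, added in portions), pentane, −40 → 0 °C; aq. NH4Cl
Reagents that add atoms: none
Why: α-Elimination of HCl from chloroform by tert-butoxide gives singlet dichlorocarbene 16, which adds in a concerted cheletropic [2+1] fashion to the strained, electron-rich C9=C11 enol ether and so closes the three-membered ring C9–C10–C11 of bicycle 17. The central C9–C11 bond of 17 then opens by disrotatory cyclopropyl-to-allyl ionisation with departure of the endo chloride (the only mode a small fused ring allows), assisted by the C9 siloxy oxygen and by release of bicyclopentane strain, and chloride removes the triethylsilyl group from the resulting oxocarbenium ion to leave the C9 ketone conjugated with C10(Cl)=C11. The five-membered ring is therefore not closed end to end but arises by enlargement of the four-membered ring through this electrocyclic opening. The closest known reaction type is the dihalocarbene homologation of cyclic silyl enol ethers to 2-halocycloalkenones, together with the spontaneous opening of dihalocarbene–cyclobutene adducts to 2,3-dihalocyclopentenes. No stereocentre is created, since C9 and C11 end as sp2 carbons and the face of carbene attack is immaterial, while C12 is not touched and keeps the configuration set in step 7. The step needs chemoselectivity for the enol ether over the C14=C15 alkene, which should follow from the much higher nucleophilicity and strain of the siloxycyclobutene towards the electrophilic carbene, from keeping the base as the limiting reagent and from working at −40 to 0 °C, which also forestalls thermal opening of the cyclobutene.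

Step 9
Reactants: 19 hex-5-ynoic acid
Product: 21 7-hydroxyhept-5-ynoic acid, via dilithiated acid 20 (not isolated)
Conditions: n-BuLi (2.1 equiv), THF, −78 → 0 °C; (CH2O)n, 0 → 20 °C; 1 M HCl
Reagents that add atoms: formaldehyde (as paraformaldehyde), C=O
Why: Hydroxymethylation of a lithium acetylide with formaldehyde; the first equivalent of base gives the carboxylate, which shields the acid carbon, and the second gives the acetylide that adds to formaldehyde and supplies C7.

Step 10
Reactants: 21 7-hydroxyhept-5-ynoic acid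
Product: 22 methyl 7-hydroxyhept-5-ynoate
Conditions: MeOH, H2SO4 (cat.), 20 °C
Reagents that add atoms: methanol, CO
Why: Fischer esterification in methanol; the primary propargylic alcohol is unchanged under dilute acid.

Step 11
Reactants: 22 methyl 7-hydroxyhept-5-ynoate
Product: 23 methyl (Z)-7-hydroxyhept-5-enoate
Conditions: H2 (1 atm), Pd/CaCO3 poisoned with Pb(OAc)2 (Lindlar catalyst), quinoline, EtOAc, 20 °C
Reagents that add atoms: none
Why: Lindlar semihydrogenation; syn addition of H2 gives the C5=C6 Z alkene, and the allylic alcohol and the ester are not reduced.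

Step 12
Reactants: 23 methyl (Z)-7-hydroxyhept-5-enoate
Product: 24 methyl (Z)-7-oxohept-5-enoate
Conditions: Dess–Martin periodinane, NaHCO3, CH2Cl2, 0 °C; used at once
Reagents that add atoms: none
Why: Dess–Martin oxidation of a primary allylic alcohol under buffered, cold conditions, which keeps the Z-enal from isomerising to the E-enal.

Step 13
Reactants: 18 (S)-4-[(tert-butyldimethylsilyl)oxy]-2-chloro-4-[(Z)-oct-2-en-1-yl]cyclopent-2-en-1-one; 24 methyl (Z)-7-oxohept-5-enoate
Product: 26 methyl (5Z)-7-[(2S)-2-[(tert-butyldimethylsilyl)oxy]-4-chloro-2-[(Z)-oct-2-en-1-yl]-5-oxocyclopent-3-en-1-yl]-7-hydroxyhept-5-enoate (mixture of C7/C8 diastereomers), via lithium dienolate 25 (not isolated)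
Conditions: LiN(iPr)2 (1.05 equiv), THF, −78 °C; then 24, −78 °C; aq. NH4Cl at −78 °C
Reagents that add atoms: none
Why: Aldol addition of a kinetic lithium enolate; C8 is the only enolisable position of 18, dienolate 25 adds 1,2 to the enal at −78 °C, and the new centres C7 and C8 form as a mixture that is of no consequence because both become sp2 in step 14.

Step 14
Reactants: 26 methyl (5Z)-7-[(2S)-2-[(tert-butyldimethylsilyl)oxy]-4-chloro-2-[(Z)-oct-2-en-1-yl]-5-oxocyclopent-3-en-1-yl]-7-hydroxyhept-5-enoate
Product: 28 methyl (5Z,7E)-7-[(2R)-2-[(tert-butyldimethylsilyl)oxy]-4-chloro-2-[(Z)-oct-2-en-1-yl]-5-oxocyclopent-3-en-1-ylidene]hept-5-enoate, via C7 mesylate 27 (not isolated)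
Conditions: MsCl, Et3N, CH2Cl2, −20 °C; then DBU, −20 → 0 °C, dark
Reagents that add atoms: none
Why: Mesylation followed by E1cB elimination through the C8 enolate, expected to favour the 7E geometry (C6 anti to the C9 carbonyl) as is usual for 2-alkylidenecyclopentanones; C5=C6 should stay Z if base contact is short and light is excluded, the minor 7Z isomer is removed by chromatography, and the C12 descriptor changes from S to R only because C8 gains priority on becoming sp2.

Step 15
Reactants: 28 methyl (5Z,7E)-7-[(2R)-2-[(tert-butyldimethylsilyl)oxy]-4-chloro-2-[(Z)-oct-2-en-1-yl]-5-oxocyclopent-3-en-1-ylidene]hept-5-enoate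
Product: 29 methyl (5Z,7E)-7-[(2R)-4-chloro-2-hydroxy-2-[(Z)-oct-2-en-1-yl]-5-oxocyclopent-3-en-1-ylidene]hept-5-enoate
Conditions: 48% aq. HF, MeCN, 0 → 20 °C
Reagents that add atoms: none
Why: Acidic fluoride cleavage of the silyl ether; HF is not basic, so the base-sensitive cross-conjugated dienone, the ester and both Z-alkenes are untouched, and the tertiary alcohol does not ionise because the cation would be flanked by the electron-poor dienone.

Step 16
Reactants: 29 methyl (5Z,7E)-7-[(2R)-4-chloro-2-hydroxy-2-[(Z)-oct-2-en-1-yl]-5-oxocyclopent-3-en-1-ylidene]hept-5-enoate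
Product: 30 methyl (5Z,7E)-7-[(2R)-2-acetoxy-4-chloro-2-[(Z)-oct-2-en-1-yl]-5-oxocyclopent-3-en-1-ylidene]hept-5-enoate
Conditions: Ac2O, DMAP (cat.), Et3N, CH2Cl2, 20 °C
Reagents that add atoms: acetic anhydride, CC(=O)OC(C)=O
Why: Nucleophile-catalysed acylation (acetylpyridinium transfer from DMAP) of the tertiary alcohol; no bond at C12 is broken, so its configuration is retained.

Compound list
1 | 3-chloro-2-(chloromethyl)prop-1-ene | C=C(CCl)CCl | starting material
2 | 2,2-bis(chloromethyl)oxirane | ClCC1(CCl)CO1 | intermediate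
3 | hept-1-yne | CCCCCC#C | starting material
4 | hept-1-ynyllithium | [Li]C#CCCCCC | intermediate (not isolated)
5 | 1-chloro-2-(chloromethyl)dec-4-yn-2-ol | CCCCCC#CCC(O)(CCl)CCl | intermediate
6 | (Z)-1-chloro-2-(chloromethyl)dec-4-en-2-ol | CCCCC/C=C\CC(O)(CCl)CCl | intermediate
7 | 1,3-dithiane | C1CSCSC1 | starting material
8 | 2-lithio-1,3-dithiane | [Li]C1SCCCS1 | intermediate (not isolated)
9 | 2-(chloromethyl)-2-[(Z)-oct-2-en-1-yl]oxirane (racemic) | CCCCC/C=C\CC1(CCl)CO1 | intermediate (not isolated)
10 | 2-({2-[(Z)-oct-2-en-1-yl]oxiran-2-yl}methyl)-1,3-dithiane (racemic) | CCCCC/C=C\CC1(CC2SCCCS2)CO1 | intermediate (not isolated)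
11 | 2-[(Z)-oct-2-en-1-yl]-5,9-dithiaspiro[3.5]nonan-2-ol (achiral) | CCCCC/C=C\CC1(O)CC2(C1)SCCCS2 | intermediate
12 | tert-butyldimethyl({2-[(Z)-oct-2-en-1-yl]-5,9-dithiaspiro[3.5]nonan-2-yl}oxy)silane | CCCCC/C=C\CC1(O[Si](C)(C)C(C)(C)C)CC2(C1)SCCCS2 | intermediate
13 | 3-[(tert-butyldimethylsilyl)oxy]-3-[(Z)-oct-2-en-1-yl]cyclobutan-1-one (achiral, mirror plane through C9 and C12) | CCCCC/C=C\CC1(O[Si](C)(C)C(C)(C)C)CC(=O)C1 | intermediate
14 | (S)-3-[(tert-butyldimethylsilyl)oxy]-3-[(Z)-oct-2-en-1-yl]-1-[(triethylsilyl)oxy]cyclobut-1-ene | CCCCC/C=C\C[C@@]1(O[Si](C)(C)C(C)(C)C)C=C(O[Si](CC)(CC)CC)C1 | intermediate (precursor of the key step)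
15 | chloroform | ClC(Cl)Cl | starting material
16 | dichlorocarbene | Cl[C]Cl | intermediate (not isolated)
17 | 3-[(tert-butyldimethylsilyl)oxy]-5,5-dichloro-3-[(Z)-oct-2-en-1-yl]-1-[(triethylsilyl)oxy]bicyclo[2.1.0]pentane, drawn with the CCl2 bridge on the ring face opposite to OTBS (the other face isomer gives the same product) | CCCCC/C=C\C[C@]1(O[Si](C)(C)C(C)(C)C)C[C@]2(O[Si](CC)(CC)CC)C(Cl)(Cl)[C@H]12 | intermediate (not isolated)
18 | (S)-4-[(tert-butyldimethylsilyl)oxy]-2-chloro-4-[(Z)-oct-2-en-1-yl]cyclopent-2-en-1-one | CCCCC/C=C\C[C@@]1(O[Si](C)(C)C(C)(C)C)C=C(Cl)C(=O)C1 | intermediate (product of the key step)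
19 | hex-5-ynoic acid | C#CCCCC(=O)O | starting material
20 | lithium 6-lithiohex-5-ynoate | [Li]C#CCCCC(=O)O[Li] | intermediate (not isolated)
21 | 7-hydroxyhept-5-ynoic acid | OCC#CCCCC(=O)O | intermediate
22 | methyl 7-hydroxyhept-5-ynoate | COC(=O)CCCC#CCO | intermediate
23 | methyl (Z)-7-hydroxyhept-5-enoate | COC(=O)CCC/C=C\CO | intermediate
24 | methyl (Z)-7-oxohept-5-enoate | COC(=O)CCC/C=C\C=O | intermediate
25 | lithium dienolate of 18 (C8=C9–OLi, C10=C11; C12 unchanged) | CCCCC/C=C\C[C@@]1(O[Si](C)(C)C(C)(C)C)C=C(Cl)C(O[Li])=C1 | intermediate (not isolated)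
26 | methyl (5Z)-7-[(2S)-2-[(tert-butyldimethylsilyl)oxy]-4-chloro-2-[(Z)-oct-2-en-1-yl]-5-oxocyclopent-3-en-1-yl]-7-hydroxyhept-5-enoate (C7/C8 diastereomers) | CCCCC/C=C\C[C@@]1(O[Si](C)(C)C(C)(C)C)C=C(Cl)C(=O)C1C(O)/C=C\CCCC(=O)OC | intermediate
27 | C7 methanesulfonate of 26 (C7/C8 diastereomers) | CCCCC/C=C\C[C@@]1(O[Si](C)(C)C(C)(C)C)C=C(Cl)C(=O)C1C(OS(C)(=O)=O)/C=C\CCCC(=O)OC | intermediate (not isolated)
28 | methyl (5Z,7E)-7-[(2R)-2-[(tert-butyldimethylsilyl)oxy]-4-chloro-2-[(Z)-oct-2-en-1-yl]-5-oxocyclopent-3-en-1-ylidene]hept-5-enoate | CCCCC/C=C\C[C@@]1(O[Si](C)(C)C(C)(C)C)C=C(Cl)C(=O)/C1=C/C=C\CCCC(=O)OC | intermediate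
29 | methyl (5Z,7E)-7-[(2R)-4-chloro-2-hydroxy-2-[(Z)-oct-2-en-1-yl]-5-oxocyclopent-3-en-1-ylidene]hept-5-enoate | CCCCC/C=C\C[C@@]1(O)C=C(Cl)C(=O)/C1=C/C=C\CCCC(=O)OC | intermediate
30 | methyl (5Z,7E)-7-[(2R)-2-acetoxy-4-chloro-2-[(Z)-oct-2-en-1-yl]-5-oxocyclopent-3-en-1-ylidene]hept-5-enoate | CCCCC/C=C\C[C@@]1(OC(C)=O)C=C(Cl)C(=O)/C1=C/C=C\CCCC(=O)OC | target

Total step count: 16.
Longest linear sequence: 12 steps (steps 1–8, then 13–16); the aldehyde branch (steps 9–12) joins at step 13.

Steps most likely to fail

Step 8 (key step). The enol ether may be consumed before the carbene reaches it, either by loss of the enol silyl group to tert-butoxide or by thermal opening of the siloxycyclobutene to a diene. Carbene may also be spent on the C14=C15 alkene or on the product enone. The fallback sets out from 14 and comes back to the route at 18; it enlarges the ring under non-basic conditions and adds the chlorine afterwards. Cyclopropanation of 14 with Et2Zn and CH2I2 in CH2Cl2 at 0 °C (Simmons–Smith reaction, Furukawa variant) should give 3-[(tert-butyldimethylsilyl)oxy]-3-[(Z)-oct-2-en-1-yl]-1-[(triethylsilyl)oxy]bicyclo[2.1.0]pentane F1. FeCl3 in DMF at 0 °C (Ito–Saegusa oxidative opening of the central bond) should then give 3-chloro-4-[(tert-butyldimethylsilyl)oxy]-4-[(Z)-oct-2-en-1-yl]cyclopentan-1-one F2, which NaOAc in MeOH converts to (S)-4-[(tert-butyldimethylsilyl)oxy]-4-[(Z)-oct-2-en-1-yl]cyclopent-2-en-1-one F3. Weitz–Scheffer epoxidation (H2O2, NaOH, MeOH, 0 °C), which leaves the isolated Z-alkene alone, gives 4-[(tert-butyldimethylsilyl)oxy]-4-[(Z)-oct-2-en-1-yl]-6-oxabicyclo[3.1.0]hexan-2-one F4. HCl in Et2O/CH2Cl2 at 0 °C opens the epoxide at C10 to 2-chloro-3-hydroxy-4-[(tert-butyldimethylsilyl)oxy]-4-[(Z)-oct-2-en-1-yl]cyclopentan-1-one F5, which loses water in the flask to give 18.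

Step 7. Discrimination between the two enantiotopic methylenes may be poor, because the amide must also keep to the ring face remote from OTBS, and exchange between the enolate and unreacted ketone before silylation would erode the enantiomeric purity further. The fallback sets out from 13 and comes back to the route at 18; it replaces asymmetric enolisation by resolution. Enolisation of 13 with LiN(iPr)2 and Et3SiCl in THF at −78 °C gives racemic 3-[(tert-butyldimethylsilyl)oxy]-3-[(Z)-oct-2-en-1-yl]-1-[(triethylsilyl)oxy]cyclobut-1-ene F6. The ring enlargement of step 8 then gives racemic 4-[(tert-butyldimethylsilyl)oxy]-2-chloro-4-[(Z)-oct-2-en-1-yl]cyclopent-2-en-1-one F7, and preparative chromatography on a chiral stationary phase (a cellulose or amylose carbamate) separates 18 from its enantiomer. The same separation can polish material of incomplete enantiomeric purity from the main route.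

Step 4. The second lithiation, which has to take place beside an epoxide, may be outrun by intermolecular opening of that epoxide (oligomers), or the sequence may stall at the epoxy dithiane. The fallback sets out from 6 and comes back to the route at 13; it uses a much more acidic one-carbon unit and unmasks the ketone by oxidation. Aqueous NaOH closes 6 to oxirane 9, which is isolated here. Lithiated methyl phenyl sulfone (PhSO2CH3, n-BuLi, THF, −78 °C) opens the oxirane at CH2 and the alkoxide re-closes onto the chloromethyl group. A second equivalent of n-BuLi regenerates the sulfonyl carbanion at −78 °C, which closes the ring to 1-[(Z)-oct-2-en-1-yl]-3-(phenylsulfonyl)cyclobutan-1-ol F8 (cis/trans mixture), the reaction type known for epichlorohydrin. TBSOTf and 2,6-lutidine give tert-butyldimethyl({1-[(Z)-oct-2-en-1-yl]-3-(phenylsulfonyl)cyclobutyl}oxy)silane F9. Lithiation α to the sulfone (n-BuLi, THF, −78 °C) and oxidation of the carbanion with Me3SiOOSiMe3 (oxidative desulfonylation) then give ketone 13.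

Further compounds
F1 | step 8 | 3-[(tert-butyldimethylsilyl)oxy]-3-[(Z)-oct-2-en-1-yl]-1-[(triethylsilyl)oxy]bicyclo[2.1.0]pentane (CH2 bridge drawn on the face opposite to OTBS) | CCCCC/C=C\C[C@]1(O[Si](C)(C)C(C)(C)C)C[C@]2(O[Si](CC)(CC)CC)C[C@H]12
F2 | step 8 | 3-chloro-4-[(tert-butyldimethylsilyl)oxy]-4-[(Z)-oct-2-en-1-yl]cyclopentan-1-one (both C11 epimers) | CCCCC/C=C\C[C@@]1(O[Si](C)(C)C(C)(C)C)C(Cl)CC(=O)C1
F3 | step 8 | (S)-4-[(tert-butyldimethylsilyl)oxy]-4-[(Z)-oct-2-en-1-yl]cyclopent-2-en-1-one | CCCCC/C=C\C[C@@]1(O[Si](C)(C)C(C)(C)C)C=CC(=O)C1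
F4 | step 8 | 4-[(tert-butyldimethylsilyl)oxy]-4-[(Z)-oct-2-en-1-yl]-6-oxabicyclo[3.1.0]hexan-2-one (epoxide face isomers) | CCCCC/C=C\C[C@@]1(O[Si](C)(C)C(C)(C)C)C2OC2C(=O)C1
F5 | step 8 | 2-chloro-3-hydroxy-4-[(tert-butyldimethylsilyl)oxy]-4-[(Z)-oct-2-en-1-yl]cyclopentan-1-one (C10/C11 diastereomers) | CCCCC/C=C\C[C@@]1(O[Si](C)(C)C(C)(C)C)C(O)C(Cl)C(=O)C1
F6 | step 7 | racemic 3-[(tert-butyldimethylsilyl)oxy]-3-[(Z)-oct-2-en-1-yl]-1-[(triethylsilyl)oxy]cyclobut-1-ene | CCCCC/C=C\CC1(O[Si](C)(C)C(C)(C)C)C=C(O[Si](CC)(CC)CC)C1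
F7 | step 7 | racemic 4-[(tert-butyldimethylsilyl)oxy]-2-chloro-4-[(Z)-oct-2-en-1-yl]cyclopent-2-en-1-one | CCCCC/C=C\CC1(O[Si](C)(C)C(C)(C)C)C=C(Cl)C(=O)C1
F8 | step 4 | 1-[(Z)-oct-2-en-1-yl]-3-(phenylsulfonyl)cyclobutan-1-ol (cis/trans mixture) | CCCCC/C=C\CC1(O)CC(C1)S(=O)(=O)c1ccccc1
F9 | step 4 | tert-butyldimethyl({1-[(Z)-oct-2-en-1-yl]-3-(phenylsulfonyl)cyclobutyl}oxy)silane (cis/trans mixture) | CCCCC/C=C\CC1(O[Si](C)(C)C(C)(C)C)CC(C1)S(=O)(=O)c1ccccc1
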